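## Retrosynthetic overview

1. The target comes from global desilylation of a tris-silyl ether, itself made by esterifying the C8 alcohol of a trans-decalin with O-silylated 2-(hydroxymethyl)acrylic acid.
2. Ring B is closed last through the C7–C8 bond: an allylic acetate is turned into a 2-(methoxycarbonyl)allylindium that adds to a C8 aldehyde, which also creates the C11=C13 methylene ester.
3. Ring A is formed second by a semipinacol ring expansion of a 1-(2,3-epoxyalkyl)cyclopentanol: C10 shifts from C4 to C5, giving the C4 ketone, the C5–C10 bond and the C6 carbinol in one step.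
4. The epoxy alcohol comes from Shi epoxidation, a hydroxyl-directed C1 reduction and a desymmetrising enantioselective alkenylation of 2-allyl-2-methylcyclopentane-1,3-dione (the purchased five-membered ring) with an alkenylzinc.
5. The alkenylzinc comes from an enyne ester built by a Morita–Baylis–Hillman reaction of 3-(trimethylsilyl)propynal with methyl acrylate.

Assumption 1: atom labels C1–C13 are the positions the atoms take in the target (ring A = C1–C5 and C10; ring B = C5–C10; methyl on C10; C11(=C13)–C12O2Me on C7); compounds 4 and 22 are taken as commercially available.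

Assumption 2: the (1R,2R) enantiomer of the bis(sulfonamide) diol ligand is taken as the one that gives the (4S,10R) adduct 12; if induction is opposite, the (1S,2S) ligand is used in the same step.

## Route

Step 1
Reactants: 1 2-methylcyclopentane-1,3-dione; 2 allyl bromide
Product: 3 2-allyl-2-methylcyclopentane-1,3-dione
Conditions: NaOH (1.0 equiv, 1 M in H2O), allyl bromide (1.5 equiv), rt, 24 h
Reagents that add atoms: none
Why: C-alkylation of the stabilised 1,3-dione enolate with an allylic halide installs C9/C8 and makes C10 a prochiral quaternary carbon; no stereocentre is formed.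

Step 2
Reactants: 4 3-(trimethylsilyl)prop-2-ynal; 5 methyl acrylate
Product: 6 methyl 3-hydroxy-2-methylidene-5-(trimethylsilyl)pent-4-ynoate (racemic)
Conditions: 1,4-diazabicyclo[2.2.2]octane (DABCO, 20 mol%), 1,4-dioxane, 0 °C → rt
Reagents that add atoms: none
Why: Morita–Baylis–Hillman reaction of an activated ynal joins C7 to C11 and brings in C12/C13; the carbinol stereocentre is erased in step 3.

Step 3
Reactants: 6 methyl 3-hydroxy-2-methylidene-5-(trimethylsilyl)pent-4-ynoate
Product: 8 methyl (2E)-2-(acetoxymethyl)-5-(trimethylsilyl)pent-2-en-4-ynoate, via secondary acetate 7 (not isolated)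
Conditions: Ac2O (1.5 equiv), TMSOTf (5 mol%), CH2Cl2, 0 °C → rt
Reagents that add atoms: acetic anhydride CC(=O)OC(C)=O
Why: acetylation followed by silyl-triflate-catalysed allylic 1,3-transposition of the Baylis–Hillman acetate 7 gives the thermodynamically preferred conjugated (E)-2-(acetoxymethyl)enoate with a primary, non-participating allylic acetate.

Step 4
Reactants: 8 methyl (2E)-2-(acetoxymethyl)-5-(trimethylsilyl)pent-2-en-4-ynoate
Product: 9 methyl (2E)-2-(acetoxymethyl)pent-2-en-4-ynoate
Conditions: AgNO3 (10 mol%), acetone/H2O 4:1, rt, dark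
Reagents that add atoms: none
Why: silver-catalysed protodesilylation of the C(sp)–Si bond frees the terminal alkyne without touching the acetate or methyl ester.

Step 5
Reactants: 3 2-allyl-2-methylcyclopentane-1,3-dione; 9 methyl (2E)-2-(acetoxymethyl)pent-2-en-4-ynoate
Product: 12 methyl (2E,4E)-2-(acetoxymethyl)-5-[(1S,2R)-2-allyl-1-hydroxy-2-methyl-3-oxocyclopentyl]penta-2,4-dienoate, via alkenylzirconocene 10 (not isolated), via alkenylzinc 11 (not isolated)
Conditions: 9 (1.4 equiv), Cp2Zr(H)Cl (1.4 equiv), CH2Cl2, rt, 20 min; Me2Zn (1.4 equiv), toluene, −78 °C; (1R,2R)-1,2-bis(2-hydroxycamphor-10-sulfonamido)cyclohexane (10 mol%), Ti(OiPr)4 (1.2 equiv), 3 (1.0 equiv), toluene, 0 °C → rt; aqueous work-up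
Reagents that add atoms: none
Why: Proposed new method: a catalyst-controlled desymmetrisation in which alkenylzinc 11 (from syn-hydrozirconation of 9 to 10 and Zr-to-Zn exchange) is transferred inside a chiral titanium bis(sulfonamide)-diolate complex to one carbonyl face only; because the alkenyl group must also enter anti to the allyl group (syn to methyl), only one of the two enantiotopic carbonyls meets both demands, so C10 (R) and C4 (S) are set together and the C4–C5 bond is formed, while the quaternary C10 blocks enolisation and the covalent zinc/titanium alkoxide resists retro-aldol cleavage; the closest known reaction type is the titanium/bis(sulfonamide)-diol-catalysed enantioselective addition of alkyne-derived alkenylzinc reagents to simple ketones, and the closest known desymmetrisation of this dione class is enantioselective carbonyl reduction.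

Step 6
Reactants: 12 methyl (2E,4E)-2-(acetoxymethyl)-5-[(1S,2R)-2-allyl-1-hydroxy-2-methyl-3-oxocyclopentyl]penta-2,4-dienoate
Product: 13 methyl (2E,4E)-2-(acetoxymethyl)-5-[(1S,2S,3R)-2-allyl-1,3-dihydroxy-2-methylcyclopentyl]penta-2,4-dienoate
Conditions: Me4NBH(OAc)3 (4 equiv), MeCN/AcOH 1:1, −30 °C
Reagents that add atoms: none
Why: Evans–Saksena hydroxyl-directed reduction; the acetoxyborohydride bound to the tertiary C4 hydroxyl delivers hydride to C1 from the hydroxyl (allyl) face, giving the trans-1,3-diol with the C1 hydroxyl cis to the C10 methyl (1R).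

Step 7
Reactants: 13 methyl (2E,4E)-2-(acetoxymethyl)-5-[(1S,2S,3R)-2-allyl-1,3-dihydroxy-2-methylcyclopentyl]penta-2,4-dienoate
Product: 14 methyl (2E,4E)-2-(acetoxymethyl)-5-[(1S,2S,3R)-2-allyl-3-(tert-butyldimethylsilyloxy)-1-hydroxy-2-methylcyclopentyl]penta-2,4-dienoate
Conditions: TBSOTf (1.05 equiv), 2,6-lutidine (2 equiv), CH2Cl2, −78 °C
Reagents that add atoms: tert-butyldimethylsilyl triflate CC(C)(C)[Si](C)(C)OS(=O)(=O)C(F)(F)F
Why: chemoselective silylation of the secondary C1 alcohol over the more hindered tertiary carbinol at low temperature; the bulky silyl ether keeps the C1 oxygen from opening the epoxide later.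

Step 8
Reactants: 14 methyl (2E,4E)-2-(acetoxymethyl)-5-[(1S,2S,3R)-2-allyl-3-(tert-butyldimethylsilyloxy)-1-hydroxy-2-methylcyclopentyl]penta-2,4-dienoate
Product: 15 methyl (2E)-2-(acetoxymethyl)-3-{(2S,3R)-3-[(1R,2S,3R)-2-allyl-3-(tert-butyldimethylsilyloxy)-1-hydroxy-2-methylcyclopentyl]oxiran-2-yl}prop-2-enoate
Conditions: 1,2:4,5-di-O-isopropylidene-β-L-erythro-2,3-hexodiulo-2,6-pyranose (enantiomer of the fructose-derived Shi ketone, 30 mol%), KHSO5 (as 2KHSO5·KHSO4·K2SO4, 1.5 equiv), K2CO3, Bu4NHSO4 (cat.), MeCN/CH2(OMe)2/aq. Na2B4O7 buffer (pH 10.5), 0 °C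
Reagents that add atoms: potassium peroxymonosulfate [K+].[O-]S(=O)(=O)OO
Why: Shi asymmetric epoxidation; the trans-disubstituted γ,δ-alkene of the dienoate is the most reactive olefin (the terminal allyl and the ester-conjugated trisubstituted alkene are slow), and the spiro transition state of the L-series ketone delivers oxygen to the face that gives the (5R,6S) trans-epoxide under reagent control.

Step 9
Reactants: 15 methyl (2E)-2-(acetoxymethyl)-3-{(2S,3R)-3-[(1R,2S,3R)-2-allyl-3-(tert-butyldimethylsilyloxy)-1-hydroxy-2-methylcyclopentyl]oxiran-2-yl}prop-2-enoate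
Product: 17 methyl (2E,4S)-2-(acetoxymethyl)-4-[(1S,2R,3R)-2-allyl-3-(tert-butyldimethylsilyloxy)-2-methyl-6-oxocyclohexyl]-4-(triethylsilyloxy)but-2-enoate, via hydroxy ketone 16 (not isolated)
Conditions: BF3·OEt2 (1.1 equiv), CH2Cl2, −78 °C, 30 min; then 2,6-lutidine (4 equiv), TESOTf (1.3 equiv), −78 → 0 °C
Reagents that add atoms: triethylsilyl triflate CC[Si](CC)(CC)OS(=O)(=O)C(F)(F)F
Why: semipinacol rearrangement of a 2,3-epoxy alcohol (ring expansion of cyclopentanol to cyclohexanone); the more substituted ring carbon C10 migrates from C4 to C5 anti to the breaking C5–O bond (inversion at C5, retention at C10 and C6), which sets C5 (S) and C6 (S) trans to the C9 chain as a trans-decalin needs, the ester-bearing alkenyl group on C6 disfavouring ionisation there; immediate silylation of aldol 16 prevents retro-aldol and dehydration.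

Step 10
Reactants: 17 methyl (2E,4S)-2-(acetoxymethyl)-4-[(1S,2R,3R)-2-allyl-3-(tert-butyldimethylsilyloxy)-2-methyl-6-oxocyclohexyl]-4-(triethylsilyloxy)but-2-enoate
Product: 19 methyl (2E,4S)-2-(acetoxymethyl)-4-[(1S,2R,3R)-3-(tert-butyldimethylsilyloxy)-2-methyl-6-oxo-2-(2-oxoethyl)cyclohexyl]-4-(triethylsilyloxy)but-2-enoate, via ozonide 18 (not isolated)
Conditions: O3, CH2Cl2, −78 °C (Sudan red 7B end point); PPh3 (1.5 equiv), −78 °C → rt
Reagents that add atoms: ozone [O-][O+]=O
Why: ozonolysis with reductive work-up; the electron-neutral terminal alkene reacts far faster than the electron-poor trisubstituted enoate, unmasking the C8 aldehyde.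

Step 11
Reactants: 19 methyl (2E,4S)-2-(acetoxymethyl)-4-[(1S,2R,3R)-3-(tert-butyldimethylsilyloxy)-2-methyl-6-oxo-2-(2-oxoethyl)cyclohexyl]-4-(triethylsilyloxy)but-2-enoate
Product: 21 methyl 2-[(1S,2R,3S,4aR,5R,8aS)-5-(tert-butyldimethylsilyloxy)-3-hydroxy-4a-methyl-8-oxo-1-(triethylsilyloxy)decahydronaphthalen-2-yl]prop-2-enoate, via allylindium 20 (not isolated)
Conditions: Pd(PPh3)4 (5 mol%), InI (1.5 equiv), THF, rt; aqueous work-up
Reagents that add atoms: none
Why: palladium/indium umpolung carbonyl allylation (intramolecular Barbier type); zerovalent palladium and monovalent indium iodide turn the allylic acetate into nucleophilic allylindium 20, which adds through its γ-carbon C7 to the aldehyde (not the ketone) in a chair transition state with the C6 silyloxy group, the ester-bearing carbon and the aldehyde oxygen all equatorial (an axial oxygen would clash with the axial C10 methyl), setting 7α-H and 8α-OH and closing ring B as a trans-decalin with the C11=C13 methylene ester in place.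

Step 12
Reactants: 22 2-(hydroxymethyl)prop-2-enoic acid
Product: 24 2-[(tert-butyldimethylsilyloxy)methyl]prop-2-enoic acid, via bis-silyl derivative 23 (not isolated)
Conditions: TBSCl (2.2 equiv), imidazole (4 equiv), DMF, rt; then K2CO3 (10 mol%), THF/H2O, rt
Reagents that add atoms: tert-butyldimethylsilyl chloride CC(C)(C)[Si](C)(C)Cl
Why: exhaustive silylation followed by selective hydrolysis of the labile silyl ester leaves the primary silyl ether and the free acid.

Step 13
Reactants: 21 methyl 2-[(1S,2R,3S,4aR,5R,8aS)-5-(tert-butyldimethylsilyloxy)-3-hydroxy-4a-methyl-8-oxo-1-(triethylsilyloxy)decahydronaphthalen-2-yl]prop-2-enoate; 24 2-[(tert-butyldimethylsilyloxy)methyl]prop-2-enoic acid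
Product: 25 methyl 2-[(1S,2R,3S,4aR,5R,8aS)-5-(tert-butyldimethylsilyloxy)-3-({2-[(tert-butyldimethylsilyloxy)methyl]prop-2-enoyl}oxy)-4a-methyl-8-oxo-1-(triethylsilyloxy)decahydronaphthalen-2-yl]prop-2-enoate
Conditions: N,N′-diisopropylcarbodiimide (1.5 equiv), 4-(dimethylamino)pyridine (0.3 equiv), CH2Cl2, 0 °C → rt
Reagents that add atoms: none
Why: Steglich esterification of the only free hydroxyl (equatorial C8–OH); no stereocentre is touched.

Step 14
Reactants: 25 methyl 2-[(1S,2R,3S,4aR,5R,8aS)-5-(tert-butyldimethylsilyloxy)-3-({2-[(tert-butyldimethylsilyloxy)methyl]prop-2-enoyl}oxy)-4a-methyl-8-oxo-1-(triethylsilyloxy)decahydronaphthalen-2-yl]prop-2-enoate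
Product: 26 methyl 2-[(1S,2S,3S,4aR,5R,8aS)-1,5-dihydroxy-3-{[2-(hydroxymethyl)prop-2-enoyl]oxy}-4a-methyl-8-oxodecahydronaphthalen-2-yl]prop-2-enoate (CNP0144895.1)
Conditions: HF·pyridine, pyridine/THF, 0 °C → rt
Reagents that add atoms: none
Why: fluoride-mediated global desilylation under buffered acidic conditions removes all three silyl ethers while avoiding the retro-aldol, β-elimination and acyl migration that base would risk.

## Compound list

1 | 2-methylcyclopentane-1,3-dione | CC1C(=O)CCC1=O | starting material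
2 | allyl bromide (3-bromoprop-1-ene) | C=CCBr | starting material
3 | 2-allyl-2-methylcyclopentane-1,3-dione | C=CCC1(C)C(=O)CCC1=O | intermediate
4 | 3-(trimethylsilyl)prop-2-ynal | C[Si](C)(C)C#CC=O | starting material
5 | methyl acrylate | C=CC(=O)OC | starting material
6 | methyl 3-hydroxy-2-methylidene-5-(trimethylsilyl)pent-4-ynoate (racemic) | C=C(C(O)C#C[Si](C)(C)C)C(=O)OC | intermediate
7 | methyl 3-acetoxy-2-methylidene-5-(trimethylsilyl)pent-4-ynoate (racemic, not isolated) | C=C(C(OC(C)=O)C#C[Si](C)(C)C)C(=O)OC | intermediate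
8 | methyl (2E)-2-(acetoxymethyl)-5-(trimethylsilyl)pent-2-en-4-ynoate | CC(=O)OC/C(C(=O)OC)=C\C#C[Si](C)(C)C | intermediate
9 | methyl (2E)-2-(acetoxymethyl)pent-2-en-4-ynoate | CC(=O)OC/C(C(=O)OC)=C\C#C | intermediate
10 | chlorobis(cyclopentadienyl)[(1E,3E)-5-acetoxy-4-(methoxycarbonyl)penta-1,3-dien-1-yl]zirconium (not isolated) | CC(=O)OC/C(C(=O)OC)=C\C=C\[Zr](Cl)(C1C=CC=C1)C1C=CC=C1 | intermediate
11 | [(1E,3E)-5-acetoxy-4-(methoxycarbonyl)penta-1,3-dien-1-yl](methyl)zinc (not isolated) | CC(=O)OC/C(C(=O)OC)=C\C=C\[Zn]C | intermediate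
12 | methyl (2E,4E)-2-(acetoxymethyl)-5-[(1S,2R)-2-allyl-1-hydroxy-2-methyl-3-oxocyclopentyl]penta-2,4-dienoate (tertiary OH cis to allyl) | C=CC[C@@]1(C)C(=O)CC[C@]1(O)/C=C/C=C(\COC(C)=O)C(=O)OC | intermediate
13 | methyl (2E,4E)-2-(acetoxymethyl)-5-[(1S,2S,3R)-2-allyl-1,3-dihydroxy-2-methylcyclopentyl]penta-2,4-dienoate (secondary OH cis to methyl) | C=CC[C@@]1(C)[C@H](O)CC[C@]1(O)/C=C/C=C(\COC(C)=O)C(=O)OC | intermediate
14 | methyl (2E,4E)-2-(acetoxymethyl)-5-[(1S,2S,3R)-2-allyl-3-(tert-butyldimethylsilyloxy)-1-hydroxy-2-methylcyclopentyl]penta-2,4-dienoate | C=CC[C@@]1(C)[C@H](O[Si](C)(C)C(C)(C)C)CC[C@]1(O)/C=C/C=C(\COC(C)=O)C(=O)OC | intermediate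
15 | methyl (2E)-2-(acetoxymethyl)-3-{(2S,3R)-3-[(1R,2S,3R)-2-allyl-3-(tert-butyldimethylsilyloxy)-1-hydroxy-2-methylcyclopentyl]oxiran-2-yl}prop-2-enoate | C=CC[C@@]1(C)[C@H](O[Si](C)(C)C(C)(C)C)CC[C@]1(O)[C@@H]2O[C@H]2/C=C(\COC(C)=O)C(=O)OC | intermediate
16 | methyl (2E,4S)-2-(acetoxymethyl)-4-[(1S,2R,3R)-2-allyl-3-(tert-butyldimethylsilyloxy)-2-methyl-6-oxocyclohexyl]-4-hydroxybut-2-enoate (not isolated) | C=CC[C@@]1(C)[C@H](O[Si](C)(C)C(C)(C)C)CCC(=O)[C@@H]1[C@@H](O)/C=C(\COC(C)=O)C(=O)OC | intermediate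
17 | methyl (2E,4S)-2-(acetoxymethyl)-4-[(1S,2R,3R)-2-allyl-3-(tert-butyldimethylsilyloxy)-2-methyl-6-oxocyclohexyl]-4-(triethylsilyloxy)but-2-enoate | C=CC[C@@]1(C)[C@H](O[Si](C)(C)C(C)(C)C)CCC(=O)[C@@H]1[C@@H](O[Si](CC)(CC)CC)/C=C(\COC(C)=O)C(=O)OC | intermediate
18 | ozonide of 17: the allyl CH=CH2 is converted into a 1,2,4-trioxolan-3-ylmethyl group (not isolated) | C1OC(C[C@@]2(C)[C@H](O[Si](C)(C)C(C)(C)C)CCC(=O)[C@@H]2[C@@H](O[Si](CC)(CC)CC)/C=C(\COC(C)=O)C(=O)OC)OO1 | intermediate
19 | methyl (2E,4S)-2-(acetoxymethyl)-4-[(1S,2R,3R)-3-(tert-butyldimethylsilyloxy)-2-methyl-6-oxo-2-(2-oxoethyl)cyclohexyl]-4-(triethylsilyloxy)but-2-enoate | O=CC[C@@]1(C)[C@H](O[Si](C)(C)C(C)(C)C)CCC(=O)[C@@H]1[C@@H](O[Si](CC)(CC)CC)/C=C(\COC(C)=O)C(=O)OC | intermediate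
20 | allylindium from 19: the C13 acetoxy group is replaced by an acetato(iodo)indium group, trivalent indium, alkene geometry not fixed (not isolated) | O=CC[C@@]1(C)[C@H](O[Si](C)(C)C(C)(C)C)CCC(=O)[C@@H]1[C@@H](O[Si](CC)(CC)CC)C=C(C[In](I)OC(C)=O)C(=O)OC | intermediate
21 | methyl 2-[(1S,2R,3S,4aR,5R,8aS)-5-(tert-butyldimethylsilyloxy)-3-hydroxy-4a-methyl-8-oxo-1-(triethylsilyloxy)decahydronaphthalen-2-yl]prop-2-enoate (1β-OTBS, 6α-OTES, 8α-OH, 5α-H, 7α-H, 10β-Me) | O[C@H]1C[C@@]2(C)[C@H](O[Si](C)(C)C(C)(C)C)CCC(=O)[C@@H]2[C@@H](O[Si](CC)(CC)CC)[C@@H]1C(=C)C(=O)OC | intermediate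
22 | 2-(hydroxymethyl)prop-2-enoic acid | C=C(CO)C(=O)O | starting material
23 | tert-butyldimethylsilyl 2-[(tert-butyldimethylsilyloxy)methyl]prop-2-enoate (not isolated) | C=C(CO[Si](C)(C)C(C)(C)C)C(=O)O[Si](C)(C)C(C)(C)C | intermediate
24 | 2-[(tert-butyldimethylsilyloxy)methyl]prop-2-enoic acid | C=C(CO[Si](C)(C)C(C)(C)C)C(=O)O | intermediate
25 | methyl 2-[(1S,2R,3S,4aR,5R,8aS)-5-(tert-butyldimethylsilyloxy)-3-({2-[(tert-butyldimethylsilyloxy)methyl]prop-2-enoyl}oxy)-4a-methyl-8-oxo-1-(triethylsilyloxy)decahydronaphthalen-2-yl]prop-2-enoate | C=C(CO[Si](C)(C)C(C)(C)C)C(=O)O[C@H]1C[C@@]2(C)[C@H](O[Si](C)(C)C(C)(C)C)CCC(=O)[C@@H]2[C@@H](O[Si](CC)(CC)CC)[C@@H]1C(=C)C(=O)OC | intermediate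
26 | methyl 2-[(1S,2S,3S,4aR,5R,8aS)-1,5-dihydroxy-3-{[2-(hydroxymethyl)prop-2-enoyl]oxy}-4a-methyl-8-oxodecahydronaphthalen-2-yl]prop-2-enoate (1β,6α-dihydroxy, 8α-acyloxy, 4-oxo, 5α-H, 7α-H, 10β-Me) | C=C(CO)C(=O)O[C@H]1C[C@@]2(C)[C@H](O)CCC(=O)[C@@H]2[C@@H](O)[C@@H]1C(=C)C(=O)OC | target

## Step count and risks

Total step count: 14 (one-pot operations counted as one step). Longest linear sequence: 12 (steps 2–11, 13, 14).

Three steps most likely to fail:

Step 5 (the proposed new desymmetrising alkenylation). It may give low enantioselectivity, double addition or retro-aldol ring opening. The fallback uses known chemistry, sets out from 3 and comes back at 12. Baker's yeast (sucrose, H2O, 30 °C) reduces 3 to the known (2S,3S)-2-allyl-3-hydroxy-2-methylcyclopentan-1-one F1, with the hydroxyl cis to allyl, which fixes C10. F1 is then treated with 2.5 equiv of alkenylzinc 11 (made as in step 5) and Ti(OiPr)4 with the racemic bis(sulfonamide) diol ligand. The zinc alkoxide and the allyl group shield one face, so the alkenyl group enters cis to methyl and gives methyl (2E,4E)-2-(acetoxymethyl)-5-[(1S,2S,3S)-2-allyl-1,3-dihydroxy-2-methylcyclopentyl]penta-2,4-dienoate F2. Dess–Martin periodinane oxidises only the secondary carbinol of F2 and returns 12; the first stereocentre serves only to break the symmetry and is erased.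

Step 9 (semipinacol ring expansion). C3 could migrate instead of C10, the Lewis acid could open the epoxide at C6, or the C1 silyl ether could attack C5. The fallback sets out from 15 and comes back at 16. The tertiary hydroxyl of 15 is capped with TMSOTf/Et3N to give methyl (2E)-2-(acetoxymethyl)-3-{(2S,3R)-3-[(1R,2S,3R)-2-allyl-3-(tert-butyldimethylsilyloxy)-2-methyl-1-(trimethylsilyloxy)cyclopentyl]oxiran-2-yl}prop-2-enoate F3. F3 is rearranged with TiCl4 in CH2Cl2 at −78 °C (epoxy silyl ether rearrangement), where a silyloxy-stabilised cation drives the shift and no free hydroxyl can steer the Lewis acid. Aqueous work-up gives 16, which is silylated to 17 as in step 9.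

Step 11 (ring B closure). The indium alkoxide may lactonise onto the methyl ester, the allylmetal may undergo elimination, or the diastereoselectivity may be poor. The fallback sets out from 19 and comes back at 21 by a radical rather than an allylmetal pathway. SmI2 (2.5 equiv) in THF at −78 °C without a proton source gives the aldehyde ketyl, which adds 6-exo to C7 of the enoate. Reduction of the α-ester radical to the samarium enolate and β-elimination of acetate then give 21 directly; no new compound is made (F0).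

## Further compounds

F1 | step 5 | (2S,3S)-2-allyl-3-hydroxy-2-methylcyclopentan-1-one | C=CC[C@@]1(C)[C@@H](O)CCC1=O
F2 | step 5 | methyl (2E,4E)-2-(acetoxymethyl)-5-[(1S,2S,3S)-2-allyl-1,3-dihydroxy-2-methylcyclopentyl]penta-2,4-dienoate | C=CC[C@@]1(C)[C@@H](O)CC[C@]1(O)/C=C/C=C(\COC(C)=O)C(=O)OC
F3 | step 9 | methyl (2E)-2-(acetoxymethyl)-3-{(2S,3R)-3-[(1R,2S,3R)-2-allyl-3-(tert-butyldimethylsilyloxy)-2-methyl-1-(trimethylsilyloxy)cyclopentyl]oxiran-2-yl}prop-2-enoate | C=CC[C@@]1(C)[C@H](O[Si](C)(C)C(C)(C)C)CC[C@]1(O[Si](C)(C)C)[C@@H]2O[C@H]2/C=C(\COC(C)=O)C(=O)OC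
F0 | step 11 | none | none
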